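The data are simulated for an exercise.

the same everywhere: starting material 0.150 M; coupling partner 0.300 M

| run | free catalyst | product | time |
|---|---|---|---|
| north | 3.00 × 10⁻⁴ M |  |  |
| south-east | 1.50 × 10⁻⁴ M |  |  |
| south | 3.00 × 10⁻⁴ M | 0.0450 M |  |
| south-west | 3.00 × 10⁻⁴ M |  | 190 h |

| run | time / h | [product] / M |
|---|---|---|
| north run | 3.8 | 0.0051 |
| north run | 6.5 | 0.0100 |
| north run | 11 | 0.0144 |
| north run | 19 | 0.0223 |
| north run | 32 | 0.0385 |
| north run | 56 | 0.0597 |
| north run | 95 | 0.0867 |
| south-east run | 3.8 | 0.0023 |
| south-east run | 6.5 | 0.0046 |
| south-east run | 11 | 0.0076 |
| south-east run | 19 | 0.0130 |
| south-east run | 32 | 0.0181 |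
| south-east run | 56 | 0.0303 |
| south-east run | 95 | 0.0458 |
| south run | 3.8 | 0.0488 |
| south run | 6.5 | 0.0544 |
| south run | 11 | 0.0604 |
| south run | 19 | 0.0694 |
| south run | 32 | 0.0831 |
| south run | 56 | 0.1019 |
| south run | 95 | 0.1301 |

(standard deviation of a reading: 8 × 10⁻⁴ M)

- reaction order in [free catalyst] at the outset, round the charge of the north run, defined at two percent of the starting material turned into product
- product in the south-west run at 190 h, as a share of the starting material charged

- Overall: starting material + coupling partner -> product, with free catalyst as catalyst.
- Constant volume, constant temperature.
- Bound and free are read together.
- "The second partner" is coupling partner.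
- An order is taken over about fifteen percent of the charge, up and down.

The ratio of product made by 11 h in the north run to that in the south-east run is 1.89, for 2.00 times the catalyst, with 9.60% of the starting material turned in the north run. This reads as an order in free catalyst of 0.922, taken over a wider span than the margin asked and with a scatter of 10.5% on the south-east reading, so we commit to an order of about one.

Does product already present change the rate? The south run starts with 0.0450 M and has made 0.0851 M more by 95 h, against 0.0867 M in the north run. That ratio is 0.982, and the gap is twice the scatter of one reading, so we read no effect of added product.

Then does the rate follow the starting material left? Each unit of product uses one of starting material, so the north run at 95 h gives 0.00908 h⁻¹. This is our clock rate, a pseudo-first-order constant: the natural logarithm of starting material charged over starting material left, divided by the time. At 32 h the north run gives 0.00927 h⁻¹, the same within the readings, so up to 95 h these two readings of the north run fit a share left that shrinks by a steady factor in equal spans of time.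

The south-west run has the north charge, and 190 h is twice 95 h. If the clock rate holds beyond the readings, its share left is the square of the north share at 95 h of 42.2%, which is 17.8%, and our reckoning gives product at 82.2%.

The forecast gives an order of 1.05 (0.85 to 1.25) and 80% (73% to 85%). Its last step reads “Undetected slow catalyst decay would lower this a little, so I expect about 80%”, and our reckoning stands 2.2 percentage points above its figure.

The flask gives an order of 1.0 and 79.8%.

    free catalyst + starting material ⇌ catalyst-substrate complex (568.8 M⁻¹ h⁻¹, 79.20 h⁻¹)
    catalyst-substrate complex + coupling partner → product + free catalyst (14400 M⁻¹ h⁻¹)
    free catalyst + coupling partner ⇌ idle catalyst-reagent complex, settled at all times (57.00 M⁻¹)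
    free catalyst + starting material → spent catalyst + starting material (0.6552 M⁻¹ h⁻¹)

Through the 190 h of the south-west run, free catalyst met starting material on two paths: one to the catalyst-substrate complex, which the coupling partner turned into product, and one to spent catalyst, with a rate constant 868 times smaller. The product there stands 2.4 points below the clock's 82.2%. The south-east run, on its own clock rate of 0.00383 h⁻¹ read at 95 h, is put by the clock at half of its starting material by 181 h; it got there later, at 203 h.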